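**Retrosynthetic overview**
- The route rests on the bond between the enone β-carbon and C1 of the 4-hydroxyphenyl ring B. It is cut to a terminal aryl vinyl ketone that already carries ring A with its C2' oxygen, C3' geranyl group and C4' methoxy group, and a 4-iodophenol ether (Mizoroki–Heck).
- The vinyl ketone comes from oxidation of an aryl vinyl carbinol. Its C1'–C(carbinol) bond is made by ortho-lithiation beside the OMOM group and addition to acrolein.
- The C3'–C1'' bond to the geranyl chain is made earlier, by lithiation between the two oxygens of 3-methoxyphenol MOM ether and copper-mediated allylation with geranyl bromide.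
- No ring is formed; both benzene rings are bought. The E enone is set in the Heck step, and the E alkene of the chain comes from geranyl bromide.
- Both phenols travel as MOM ethers, which are removed together in the last step.

Key step: step 6

Assumption: the arylcopper of step 2 is drawn as monomeric ArCu. Carbinol 11 is made and used as the racemate, because its stereocentre is removed in step 4.

**Step 1**
Reactants: 1 3-methoxyphenol
Product: 3 1-methoxy-3-(methoxymethoxy)benzene, via sodium 3-methoxyphenoxide 2 (not isolated)
Conditions: NaH, DMF, 0 °C; then MOMCl, 0 °C → rt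
Reagents that add atoms: chloromethyl methyl ether (MOMCl), COCCl
Why: Williamson-type O-alkylation, in which the sodium phenoxide displaces chloride from the α-chloro ether to give the aryl MOM acetal that later directs both lithiations.

**Step 2**
Reactants: 3 1-methoxy-3-(methoxymethoxy)benzene; 4 geranyl bromide
Product: 7 2-[(2E)-3,7-dimethylocta-2,6-dien-1-yl]-1-methoxy-3-(methoxymethoxy)benzene, via 2-lithio arene 5 (not isolated), via arylcopper 6 (not isolated)
Conditions: n-BuLi, THF, 0 °C → rt; CuI (1 equiv), −30 °C; then 4, −30 °C → rt
Reagents that add atoms: none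
Why: Directed ortho-metalation removes the proton at C2, which is flanked and acidified by both OMe and OMOM, and the derived arylcopper undergoes SN2 allylic substitution at the primary carbon of geranyl bromide, so the E-configured alkene of the chain is carried over unchanged.

**Step 3**
Reactants: 7 2-geranyl-1-methoxy-3-(methoxymethoxy)benzene; 8 acrolein (freshly distilled)
Product: 11 rac-1-[3-geranyl-4-methoxy-2-(methoxymethoxy)phenyl]prop-2-en-1-ol, via 4-lithio arene 9 (not isolated), via lithium alkoxide 10 (not isolated)
Conditions: s-BuLi, TMEDA, THF, −78 °C; then 8, −78 °C; H2O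
Reagents that add atoms: none
Why: Directed ortho-metalation followed by 1,2-addition of the aryllithium to the aldehyde; OMOM is the stronger director and its only free ortho position is C4, the low temperature favours this coordination-directed ring deprotonation over removal of a benzylic-allylic proton, and the new carbinol stereocentre forms as a racemate that step 4 removes.

**Step 4**
Reactants: 11 rac-1-[3-geranyl-4-methoxy-2-(methoxymethoxy)phenyl]prop-2-en-1-ol
Product: 12 1-[3-geranyl-4-methoxy-2-(methoxymethoxy)phenyl]prop-2-en-1-one
Conditions: activated MnO2 (excess), CH2Cl2, rt; product kept cold with a trace of BHT and used at once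
Reagents that add atoms: none
Why: MnO2 oxidation of an allylic and benzylic alcohol, which runs under neutral heterogeneous conditions that leave the trisubstituted alkenes and the MOM acetal untouched and cannot over-oxidise.

**Step 5**
Reactants: 13 4-iodophenol
Product: 15 1-iodo-4-(methoxymethoxy)benzene, via sodium 4-iodophenoxide 14 (not isolated)
Conditions: NaH, DMF, 0 °C; then MOMCl, 0 °C → rt
Reagents that add atoms: chloromethyl methyl ether (MOMCl), COCCl
Why: Williamson-type O-alkylation of the phenoxide with the α-chloro ether, which masks the ring B phenol for the coupling.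

**Step 6**
Reactants: 12 1-[3-geranyl-4-methoxy-2-(methoxymethoxy)phenyl]prop-2-en-1-one; 15 1-iodo-4-(methoxymethoxy)benzene
Product: 16 xanthoangelol F bis(methoxymethyl) ether, (2E)-1-[3-geranyl-4-methoxy-2-(methoxymethoxy)phenyl]-3-[4-(methoxymethoxy)phenyl]prop-2-en-1-one
Conditions: Pd(OAc)2 (5 mol %), n-Bu4NCl, NaHCO3, DMF, 45 °C, argon, trace BHT
Reagents that add atoms: none
Why: Mizoroki–Heck reaction: zerovalent palladium formed in situ from Pd(OAc)2 inserts into the C–I bond of 15, the arylpalladium iodide adds syn across the terminal C=C of 12 with the aryl group going to the unsubstituted β-carbon, and syn β-hydride elimination releases the enone while NaHCO3 takes up HI and returns zerovalent palladium. The closest known reaction type is the ligand-free, ammonium-salt-promoted Heck arylation of methyl and aryl vinyl ketones with aryl iodides, which gives benzalacetones and chalcones, so the step applies known chemistry to a new substrate. No ring closes and no stereocentre forms; the single skeletal bond made is the one between the β-carbon and C1 of ring B. The E geometry follows from the syn-addition and syn-elimination sequence, which passes through the rotamer holding aryl and acyl groups apart, and the E chalcone is also the thermodynamic isomer. The step needs β-regioselectivity and chemoselectivity for the vinyl ketone over the two geranyl alkenes; the polarised monosubstituted enone secures the first, and the far slower insertion of trisubstituted electron-rich alkenes secures the second. The weakly basic, non-acidic medium leaves the geranyl chain and both MOM ethers intact, and the MOM cap on the 2'-oxygen rules out oxa-Michael closure to a chromanone or flavanone.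

**Step 7**
Reactants: 16 xanthoangelol F bis(methoxymethyl) ether
Product: 17 xanthoangelol F
Conditions: aq. HCl (3 M), MeOH, rt → 40 °C, stopped at full conversion; NaHCO3 work-up
Reagents that add atoms: none
Why: Acid-catalysed acetal methanolysis (MOM ether cleavage) exchanges both MOM groups to dimethoxymethane, the 2'-acetal being labilised by the hydrogen bond of the freed phenol to the ketone, while dilute acid near room temperature should neither protonate the trisubstituted alkenes nor isomerise the 2'-hydroxychalcone to the flavanone.

**Compound list**
1 | 3-methoxyphenol | COc1cccc(O)c1 | starting material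
2 | sodium 3-methoxyphenoxide | COc1cccc([O-])c1.[Na+] | intermediate (not isolated)
3 | 1-methoxy-3-(methoxymethoxy)benzene | COCOc1cccc(OC)c1 | intermediate
4 | geranyl bromide, (2E)-1-bromo-3,7-dimethylocta-2,6-diene | BrC/C=C(\C)CCC=C(C)C | starting material
5 | 2-lithio-1-methoxy-3-(methoxymethoxy)benzene | COCOc1cccc(OC)c1[Li] | intermediate (not isolated)
6 | [2-methoxy-6-(methoxymethoxy)phenyl]copper | COCOc1cccc(OC)c1[Cu] | intermediate (not isolated)
7 | 2-[(2E)-3,7-dimethylocta-2,6-dien-1-yl]-1-methoxy-3-(methoxymethoxy)benzene | COCOc1cccc(OC)c1C/C=C(\C)CCC=C(C)C | intermediate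
8 | acrolein (prop-2-enal) | C=CC=O | starting material
9 | 3-geranyl-4-methoxy-2-(methoxymethoxy)phenyllithium | COCOc1c([Li])ccc(OC)c1C/C=C(\C)CCC=C(C)C | intermediate (not isolated)
10 | lithium rac-1-[3-geranyl-4-methoxy-2-(methoxymethoxy)phenyl]prop-2-en-1-olate | [Li+].[O-]C(C=C)c1ccc(OC)c(C/C=C(\C)CCC=C(C)C)c1OCOC | intermediate (not isolated)
11 | rac-1-{3-[(2E)-3,7-dimethylocta-2,6-dien-1-yl]-4-methoxy-2-(methoxymethoxy)phenyl}prop-2-en-1-ol | C=CC(O)c1ccc(OC)c(C/C=C(\C)CCC=C(C)C)c1OCOC | intermediate
12 | 1-{3-[(2E)-3,7-dimethylocta-2,6-dien-1-yl]-4-methoxy-2-(methoxymethoxy)phenyl}prop-2-en-1-one | C=CC(=O)c1ccc(OC)c(C/C=C(\C)CCC=C(C)C)c1OCOC | intermediate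
13 | 4-iodophenol | Oc1ccc(I)cc1 | starting material
14 | sodium 4-iodophenoxide | [Na+].[O-]c1ccc(I)cc1 | intermediate (not isolated)
15 | 1-iodo-4-(methoxymethoxy)benzene | COCOc1ccc(I)cc1 | intermediate
16 | xanthoangelol F bis(methoxymethyl) ether, (2E)-1-{3-[(2E)-3,7-dimethylocta-2,6-dien-1-yl]-4-methoxy-2-(methoxymethoxy)phenyl}-3-[4-(methoxymethoxy)phenyl]prop-2-en-1-one | COCOc1ccc(/C=C/C(=O)c2ccc(OC)c(C/C=C(\C)CCC=C(C)C)c2OCOC)cc1 | intermediate
17 | xanthoangelol F, (2E)-1-{3-[(2E)-3,7-dimethylocta-2,6-dien-1-yl]-2-hydroxy-4-methoxyphenyl}-3-(4-hydroxyphenyl)prop-2-en-1-one | COc1ccc(C(=O)/C=C/c2ccc(O)cc2)c(O)c1C/C=C(\C)CCC=C(C)C | target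

**Step count**
Total: 7 steps. Longest linear sequence: 6 steps (steps 1, 2, 3, 4, 6, 7); step 5 is a one-step side branch.

**Steps most likely to fail, with fallbacks**

Step 6 (Heck coupling). The vinyl ketone may polymerise or be consumed by conjugate addition before the palladium cycle turns over, and the catalyst may fall out as palladium black. The fallback builds the enone by aldol condensation instead. It sets out from 7: lithiation as in step 3 gives aryllithium 9, which is quenched with N-methoxy-N-methylacetamide (CC(=O)N(C)OC) to give 1-[3-geranyl-4-methoxy-2-(methoxymethoxy)phenyl]ethan-1-one F4. Claisen–Schmidt condensation of this methyl ketone with commercial 4-(methoxymethoxy)benzaldehyde (COCOc1ccc(C=O)cc1) under KOH in EtOH at rt should give the E chalcone, and the route is rejoined at 16.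

Step 3 (second lithiation and acrolein addition). Deprotonation may occur at the benzylic-allylic CH2 of the geranyl chain or beside OMe instead of beside OMOM, and acrolein may polymerise under the anionic conditions. The fallback introduces the carbonyl carbon without an organolithium. It sets out from 7: the MOM group is removed under the mild conditions of step 7 to give 2-geranyl-3-methoxyphenol F1. Magnesium-mediated ortho-formylation (MgCl2, Et3N, paraformaldehyde, MeCN, reflux) attacks the only free position ortho to the phenol and should give 3-geranyl-2-hydroxy-4-methoxybenzaldehyde F2. Re-protection (MOMCl, i-Pr2NEt, CH2Cl2) gives 3-geranyl-4-methoxy-2-(methoxymethoxy)benzaldehyde F3, and addition of vinylmagnesium bromide (THF, −78 → 0 °C) rejoins the route at 11.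

Step 7 (removal of both MOM groups). Protonation of the C2''=C3'' alkene may lead to cyclisation of the chain onto the freed 2'-phenol, and the 2'-hydroxychalcone may close to the flavanone under prolonged acid. The fallback replaces protic solvolysis by silyl transfer. It sets out from 16: TMSOTf (trimethylsilyl triflate) and 2,2'-bipyridyl in CH2Cl2 at 0 °C should convert both aryl MOM ethers into silyl ethers, giving xanthoangelol F bis(trimethylsilyl) ether F5. Stirring with water in THF at rt hydrolyses the silyl ethers under near-neutral conditions and returns to the route at 17.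

**Further compounds**
F1 | step 3 | 2-geranyl-3-methoxyphenol | COc1cccc(O)c1C/C=C(\C)CCC=C(C)C
F2 | step 3 | 3-geranyl-2-hydroxy-4-methoxybenzaldehyde | COc1ccc(C=O)c(O)c1C/C=C(\C)CCC=C(C)C
F3 | step 3 | 3-geranyl-4-methoxy-2-(methoxymethoxy)benzaldehyde | COCOc1c(C=O)ccc(OC)c1C/C=C(\C)CCC=C(C)C
F4 | step 6 | 1-[3-geranyl-4-methoxy-2-(methoxymethoxy)phenyl]ethan-1-one | CC(=O)c1ccc(OC)c(C/C=C(\C)CCC=C(C)C)c1OCOC
F5 | step 7 | xanthoangelol F bis(trimethylsilyl) ether | COc1ccc(C(=O)/C=C/c2ccc(O[Si](C)(C)C)cc2)c(O[Si](C)(C)C)c1C/C=C(\C)CCC=C(C)C
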